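**The unit.** One charge of gas equals the substrate put in. Each target holds one gas and each over-reacted product two, so gas bound, in charges, is the target fraction plus twice the product fraction, and the product fraction is whatever substrate and target leave.

common to all: gas phase 16 mM (held)

| run | substrate | remark | time |
|---|---|---|---|
| oak | 0.070 M | run made earlier |  |
| birch | 0.11 M | run made earlier |  |
| flask | 0.050 M |  | 40 h |

| run | time / h | target / % | substrate / % |
|---|---|---|---|
| oak | 4.00 | 8.2 | 92.7 |
| oak | 8.00 | 13.4 | 84.4 |
| oak | 12.0 | 16.5 | 79.1 |
| oak | 15.0 | 15.0 | 76.9 |
| oak | 20.0 | 17.2 | 68.8 |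
| oak | 25.0 | 17.0 | 64.7 |
| birch | 4.00 | 5.1 | 96.1 |
| birch | 8.00 | 8.9 | 89.3 |
| birch | 12.0 | 12.3 | 86.0 |
| birch | 15.0 | 15.6 | 82.0 |
| birch | 20.0 | 15.2 | 79.7 |
| birch | 25.0 | 14.3 | 75.6 |

(each reading ± 1 percentage point)

- the target standing at 40 h, as a percentage of the substrate charged
- concentration of dissolved gas in solution at 40 h, in percent of saturation

**Two times.** At its last reading the oak run reads 0.536 charges bound and the birch run 0.345, which at their different charges comes to 1.50 mM h⁻¹ and 1.52 mM h⁻¹, equal within the scatter, so the two runs read as one average gas uptake at two charges of substrate. Taking that uptake over as a steady supply, a reckoning for this flask has two times: the 33.3 h in which one charge of gas arrives, and the 40 h asked. Their ratio is 1.20, the charges supplied, which lies beyond what the oak run bound, so the target at that point is extrapolated, not read.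

**The forecast.** It gives 12% target and 14% of saturation, holding that “dissolved gas stays well below saturation”.

**The flask.** Target stands at 14.9% and dissolved gas at 37.2% of saturation, 23 percentage points above the forecast. At 40.0 h this flask holds 1.05 charges bound and 0.119 dissolved, together 1.17 against the 1.20 supplied by the reckoning.

    dissolved gas + target → over-reacted product (k = 0.250 L mol⁻¹ min⁻¹)
    gas phase ⇌ dissolved gas, rate k2*(csat - [dissolved gas]) (kL = 0.00210 min⁻¹)
    substrate + dissolved gas ⇌ target (K = 75.0 L mol⁻¹, k = 0.440 L mol⁻¹ min⁻¹)

**A second flask.** With 0.12 M of substrate and the same time, the reckoning supplies 0.500 charges. The computed flask holds 0.540 bound and 0.0271 dissolved, with target at 14.3%.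

The earlier runs and the new flask were computed with made-up constants; the scatter is artificial.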